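Will the flask's chains reach an average of 7.0 units by 30 min, and how long will they be then? Watch the second end groups: at 0.234 M against 0.26 M of first end groups, they are the limiting reagent. The flask also holds 0.260 M of protic impurity.

Units number 0.247 M, and chains are units minus links. If every second end links, 0.0130 M of chains remain, so the length is 19.0, my bound from above. But call the leak the second ends charged that never become links: each adds one chain.

The green run has the same end groups and twice the flask's impurity.

all flasks: second end groups 0.234 M
- grey: first end groups 0.13 M; protic impurity 0.26 M; run made earlier
- ochre: first end groups 0.52 M; protic impurity 0.26 M; run made earlier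
- green: first end groups 0.26 M; protic impurity 0.52 M; run made earlier
- flask: first end groups 0.26 M; protic impurity 0.260 M; time 30 min

| run | time / min | links / % | first end groups / % |
|---|---|---|---|
| grey | 1.50 | 95.5 | 1.8 |
| grey | 5.00 | 100.1 | 1.3 |
| grey | 8.00 | 100.8 | 1.1 |
| grey | 12.0 | 101.1 | 1.0 |
| grey | 20.0 | 100.8 | 0 |
| grey | 25.0 | 100.4 | 0.2 |
| ochre | 2.00 | 45.1 | 56.4 |
| ochre | 3.00 | 44.8 | 54.8 |
| ochre | 5.00 | 44.8 | 54.5 |
| ochre | 8.00 | 43.9 | 55.9 |
| ochre | 15.0 | 45.0 | 55.7 |
| ochre | 25.0 | 45.1 | 54.8 |
| green | 2.00 | 81.6 | 17.9 |
| green | 4.00 | 88.5 | 12.0 |
| green | 6.00 | 87.6 | 13.7 |
| green | 12.0 | 87.3 | 11.9 |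
| green | 25.0 | 87.0 | 13.1 |

(readings scatter by 1 percentage point)

- each molecule carries two end groups: a chain counts once for every two ends that are left, dead ends included; the units are half of the end groups of the two monomers charged
- the analysis behind the earlier runs scatters by 1 percentage point, standard deviation

From the second reading on, the green run's links average 0.228 M, so its leak reads 0.00624 M, a reading whose points each scatter by 1 percentage point. If less impurity leaks no more, the flask's length is at least 12.8, already above 7.0. If the leak grows no faster than the impurity, the flask keeps at least half of it, 0.00312 M, and the length is at most 15.3.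

The forecast says yes and 13.5, inside my bracket, and reasons that “All runs plateau within minutes, which suggests a reversible linking equilibrium”.

The flask gives yes and 14.6, also inside.

    second end groups → decomposed reagent (k = 0.0132 /min)
    first end groups + second end groups → links (k = 15.7 /M/min)
    second end groups + protic impurity → quenched reagent (k = 0.0578 /M/min)

At 30.0 min the flask holds 0.00182 M of decomposed reagent and 0.00206 M of quenched reagent, with 0% of its second end groups left. Its leak is therefore 0.00388 M, less than green's reading of 0.00624 M, and units over chains returns 14.6: the length counts links, whichever step took the rest. In the ochre run, charged with 0.52 M of first end groups, the readings give a leak of 0.00113 M beside 0.143 M of chains from the excess, and a length of 2.62.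

The readings were generated by integration on assumed constants; noise was put on by code.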